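The numbers of this flask are those of an exercise.

- In a one-step world, left-handed substrate decays on one clock; in this flask reagent must also dissolve from the gas, which brings a second clock.

| setting | cedar | birch | oak | alder |
|---|---|---|---|---|
| left-handed substrate | 1.2 M | 1.2 M | 1.2 M | 1.2 M |
| gas | 200 mM (held) | 200 mM (held) | 200 mM (held) | 200 mM (held) |
| free catalyst | 60 mM | 60 mM | 60 mM | 60 mM |
| added ligand | 110 mM | 110 mM | 110 mM | 110 mM |
| impurity | 32 mM | 32 mM | 32 mM | 32 mM |
| right-handed substrate | 1.2 M | 1.2 M | 1.2 M | 1.2 M |
| temperature | 60 °C |  | 90 °C | 75 °C |
| time | 1.5 min | 1.5 min | 1.5 min | 1.5 min |
| remark |  | at 90 °C until 1.0 min, from then on at 60 °C |  |  |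

    reagent + free catalyst + left-handed substrate → free catalyst + left-handed product (k1 = 1.99 M⁻² s⁻¹, Ea1 = 55.0 kJ mol⁻¹)
    reagent + free catalyst + right-handed substrate → free catalyst + right-handed product (k2 = 0.0503 M⁻² s⁻¹, Ea2 = 35.0 kJ mol⁻¹)
    gas ⇌ reagent, rate k3*(csat - [reagent]) (k3 = 0.142 s⁻¹, csat = 200 mM)
    free catalyst + added ligand ⇌ idle complex, settled at all times (K4 = 15.6 M⁻¹, ΔH4 = −76.0 kJ mol⁻¹)
    free catalyst + impurity → spent catalyst (k5 = 30.0 M⁻¹ s⁻¹, Ea5 = 48.0 kJ mol⁻¹)
    (constants at 60 °C)

- free catalyst is single-handed; left-handed substrate and right-handed substrate are mirror images of each other, charged as a racemate, each of them at the stated concentration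
- at the start none of reagent is dissolved
- the list of constants is for 60 °C, to be carried to other temperatures by the activation energies and enthalpies

1. which flask leads in amount of left-handed product, in percent of the left-handed substrate and right-handed substrate together charged ("all alike" within 1.5 percentage points) (cedar / birch / oak / alder / all alike)
2. how much left-handed product is there at the end, in percent of the left-handed substrate and right-handed substrate together charged: cedar
3. how much left-handed product is there at the end, in percent of the left-handed substrate and right-handed substrate together charged: birch
4. how much left-handed product is there at the end, in percent of the left-handed substrate and right-handed substrate together charged: oak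
5. how much left-handed product is there at the end, in percent of the left-handed substrate and right-handed substrate together charged: alder

- **First instants, cedar.** Impurity is less than the catalyst, so I expect 28.0 mM of catalyst to survive. The time scale of impurity, one over the product of the step-five rate constant and the free part of the surviving catalyst, is about 3.23 s, shorter than the run.
- **The balance, cedar.** Taking added ligand at its charge gives c(free catalyst) = 10.3 mM. Correcting for the ligand held in idle complex gives 11.5 mM.
- **The balance, oak.** The equilibrium constant falls to 1.62 M⁻¹, leaving 23.8 mM free.
- **The lag.** Reagent climbs from nothing over about 7.04 s, one over the transfer coefficient.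
- **The middle.** I take reagent then to sit where gas supply matches use, and left-handed substrate to fall in a pseudo-first-order way. I carry the reaction clock, one over the product of the step-one rate constant, c(free catalyst) and the saturation concentration: 219 s in cedar, and 20.5 s in oak.
- **The gas time.** Delivering the whole left-handed charge at full transfer takes 42.3 s. Clock and gas time add, the gas time scaled by the mean share of substrate present.
- **Which step leads.** Cedar's clock is longer than the gas time, by a factor of 5.18, so the first step is the rate-limiting step there. Oak's clock is about half the gas time, so transfer counts heavily in oak.
- **The end, cedar.** Substrate falls little, so I replace its curve by the charge. The rest is 72.8 %, which gives 13.6 % left-handed product. In cedar I leave step two out of the reckoning, its rate constant being far smaller than that of step one.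
- **The end, oak.** Substrate falls far, so I take its mean as half the charge. The rest is 13.6 %, which gives 43.2 %.
- **My commitment.** I reckon birch and alder no further, but birch runs as hot as oak until 1.0 min and then cools, and alder stands at 75 °C, cooler than oak, so I name oak as leader, its clock being shorter than cedar's.
- **The forecast.** It names oak, with 14.4 % for cedar, 37.4 % for birch, 44.6 % for oak and 32 % for alder, on the ground that “the ligand holds much of that idle at 60 °C but lets go of it on heating”, and it stands higher than my oak figure.

- **Result.** The simulation puts oak first at 44.7 %, with birch at 37.1 %, alder at 31.8 % and cedar at 14.0 %.
- **What remains.** At 1.50 min, 11 % of oak's charged left-handed substrate is still there, against 72 % in cedar.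
- **The clock again.** I add the lag, the gas time multiplied by the converted share, and the clock multiplied by the natural logarithm of charge over rest. Cedar's rest then costs 1.51 min, and oak's rest costs 1.50 min of its 1.5 min.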